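**Retrosynthetic overview**

1. Ring locants (target numbering, used in all Why lines): C1 (isopropenyl), C2, C3 (CH3), C4 (C7H2–O–coumarin-7-yl), C5 (CH3 and CH2CH2CO2H), C6. The route rests on one feature: the C4 arm and the C5 methyl are vicinal and trans and lie α and β to C3, so with C3 as a ketone and C4=C5 as its enone both groups can arrive in one flask.
2. Late disconnections: CO2H ← CHO ← dioxolane; C3–CH3 ← C3 enol triflate (C2=C3) ← C3 ketone.
3. Key disconnection: C5–CH3 and C4–C7, by Me2CuLi addition to the C4=C5 enone and alkylation of the resulting enolate with 7-(chloromethoxy)coumarin (made from umbelliferone).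
4. Enone ← 5-isopropenylcyclohex-2-enone by 1,2-addition of the dioxolanylethyl Grignard reagent and oxidative 1,3-transposition; C1 ← rhodium/(R)-BINAP 1,4-addition of isopropenylboron to cyclohex-2-enone, then dehydrogenation on the C3–C4 side.
5. Ring order: no ring is formed; the carbocycle is bought as cyclohex-2-enone and the coumarin rings as umbelliferone.

Key step: step 8

Remark: the (S,S) enantiomer of the amide base in step 2 is assigned on the assumption that its proton selection follows the sense established for conformationally locked 4-substituted cyclohexanones.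

**Route**

Step 1
Reactants: 1 cyclohex-2-en-1-one; 2 isopropenylboronic acid pinacol ester
Product: 3 (R)-3-(prop-1-en-2-yl)cyclohexan-1-one
Conditions: [RhCl(C2H4)2]2 (1.5 mol %), (R)-BINAP (3.3 mol %), KOH (0.2 equiv), dioxane/H2O 10:1, 60 °C
Reagents that add atoms: none
Why: Hayashi–Miyaura rhodium-catalysed asymmetric 1,4-addition, in which the isopropenylrhodium–(R)-BINAP species inserts the enone on the face that gives the (R)-ketone (the sense known for aryl and alkenyl transfer) and so sets C1, water releasing the product.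

Step 2
Reactants: 3 (R)-3-(prop-1-en-2-yl)cyclohexan-1-one
Product: 5 trimethyl{[(5R)-5-(prop-1-en-2-yl)cyclohex-1-en-1-yl]oxy}silane, via lithium enolate 4 (not isolated)
Conditions: (S,S)-[PhCH(CH3)]2NH, n-BuLi, THF, 0 °C; Me3SiCl, then 3, −78 °C
Reagents that add atoms: chlorotrimethylsilane, C[Si](C)(C)Cl
Why: Kinetic enolisation by a chiral lithium amide with in situ silyl trapping; in the chair with equatorial isopropenyl the (S,S)-amide should take the axial proton at C4, the α-carbon remote from C1, where its own preference and the steric bias of the substituent agree, and no stereocentre is touched.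

Step 3
Reactants: 5 trimethyl{[(5R)-5-(prop-1-en-2-yl)cyclohex-1-en-1-yl]oxy}silane
Product: 6 (R)-5-(prop-1-en-2-yl)cyclohex-2-en-1-one
Conditions: Pd(OAc)2 (1.05 equiv), MeCN, rt
Reagents that add atoms: none
Why: Saegusa–Ito oxidation, in which palladation of the silyl enol ether and β-hydride elimination put the new double bond at C3=C4 exactly where the enol ether was, leaving C1 and the isopropenyl group alone.

Step 4
Reactants: 6 (R)-5-(prop-1-en-2-yl)cyclohex-2-en-1-one; 7 2-(2-bromoethyl)-1,3-dioxolane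
Product: 9 (5R)-1-[2-(1,3-dioxolan-2-yl)ethyl]-5-(prop-1-en-2-yl)cyclohex-2-en-1-ol as both carbinol epimers, via Grignard reagent 8 (not isolated)
Conditions: 7, Mg, THF, 25 °C; then 6, −78 to 0 °C; H2O
Reagents that add atoms: none
Why: Grignard 1,2-addition of a primary alkylmagnesium halide to the cyclohexenone carbonyl; the carbinol configuration does not matter because this carbon (C5) becomes sp2 in step 5.

Step 5
Reactants: 9 (5R)-1-[2-(1,3-dioxolan-2-yl)ethyl]-5-(prop-1-en-2-yl)cyclohex-2-en-1-ol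
Product: 10 (5S)-3-[2-(1,3-dioxolan-2-yl)ethyl]-5-(prop-1-en-2-yl)cyclohex-2-en-1-one
Conditions: pyridinium chlorochromate [C5H5NH][CrO3Cl] (2 equiv), NaOAc, 4 Å MS, CH2Cl2, rt
Reagents that add atoms: pyridinium chlorochromate, [O-][Cr](=O)(=O)Cl.c1cc[nH+]cc1
Why: Babler–Dauben oxidative transposition, in which the tertiary allylic chromate ester shifts [3,3] to the secondary one at C3 and is oxidised to the ketone, leaving C4=C5 conjugated; the acetate buffer protects the dioxolane, and C1 is untouched (its descriptor changes from R to S through CIP priorities only).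

Step 6
Reactants: 11 umbelliferone
Product: 12 7-[(methylsulfanyl)methoxy]-2H-chromen-2-one
Conditions: NaH, DMF, 0 °C; ClCH2SCH3, NaI (cat.), rt
Reagents that add atoms: chloromethyl methyl sulfide, CSCCl
Why: Williamson etherification of the acidic phenoxide with an α-chloro sulfide, an activated primary electrophile.

Step 7
Reactants: 12 7-[(methylsulfanyl)methoxy]-2H-chromen-2-one
Product: 13 7-(chloromethoxy)-2H-chromen-2-one
Conditions: SO2Cl2 (1.0 equiv), CH2Cl2, −78 to 0 °C; volatiles removed in vacuo, used crude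
Reagents that add atoms: sulfuryl chloride, O=S(=O)(Cl)Cl
Why: Chlorinolysis of the O,S-acetal, the standard preparation of aryl chloromethyl ethers: S-chlorination, loss of CH3SCl to the aryloxycarbenium ion and capture by chloride, the sulfide reacting far faster than the arene or the pyranone double bond.

Step 8
Reactants: 10 (5S)-3-[2-(1,3-dioxolan-2-yl)ethyl]-5-(prop-1-en-2-yl)cyclohex-2-en-1-one; 14 methyllithium; 15 CuI; 13 7-(chloromethoxy)-2H-chromen-2-one
Product: 18 (2S,3R,5S)-3-[2-(1,3-dioxolan-2-yl)ethyl]-3-methyl-2-{[(2-oxo-2H-chromen-7-yl)oxy]methyl}-5-(prop-1-en-2-yl)cyclohexan-1-one, via lithium dimethylcuprate 16 (not isolated), via lithium enolate 17 (not isolated)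
Conditions: CuI (1.05 equiv), CH3Li (2.0 equiv), Et2O, 0 °C; 10, −78 to 0 °C; 13 (2 equiv) in THF, −78 to −30 °C; aq NH4Cl/NH3, −30 °C
Reagents that add atoms: none
Why: Me2CuLi (monovalent copper) π-complexes the enone, adds oxidatively at C5 to a trivalent copper enolate and reductively eliminates to form C5–CH3, leaving lithium enolate 17 and CH3Cu; 17 then displaces chloride from the α-chloro ether 13 in an SN2 step assisted by the ether oxygen to form C4–C7. The closest known reaction type is the three-component cuprate conjugate addition–enolate trapping with alkoxymethyl chlorides. No ring is closed. C5 is set by axial attack on the half-chair that keeps the C1 isopropenyl group pseudo-equatorial, which places the new methyl trans to C1 and the dioxolanylethyl chain cis; C4 is set by chair-like axial alkylation anti to the now pseudo-axial C5 methyl, which places the C7 arm trans to that methyl and cis to the chain and to the isopropenyl group. The step needs C- over O-alkylation, which the tight lithium enolate in ether/THF without dipolar additive and the poorly ionising, electron-poor aryloxymethyl chloride favour, and it needs the chloride to outrun CH3Cu, hence two equivalents of 13 and exactly two CH3Li per CuI so that no free CH3Li reaches the lactone. Quenching cold keeps the β-aryloxy ketone from losing coumarin-7-olate by E1cB.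

Step 9
Reactants: 18 (2S,3R,5S)-3-[2-(1,3-dioxolan-2-yl)ethyl]-3-methyl-2-{[(2-oxo-2H-chromen-7-yl)oxy]methyl}-5-(prop-1-en-2-yl)cyclohexan-1-one
Product: 20 (3S,5R,6S)-5-[2-(1,3-dioxolan-2-yl)ethyl]-5-methyl-6-{[(2-oxo-2H-chromen-7-yl)oxy]methyl}-3-(prop-1-en-2-yl)cyclohex-1-en-1-yl trifluoromethanesulfonate, via potassium enolate 19 (not isolated)
Conditions: 18 added to KN(SiMe3)2 (1.1 equiv), THF, −78 °C; then N-(5-chloropyridin-2-yl)bis(trifluoromethanesulfonimide) (Comins reagent), −78 °C
Reagents that add atoms: N-(5-chloropyridin-2-yl)bis(trifluoromethanesulfonimide), O=S(=O)(N(c1ccc(Cl)cn1)S(=O)(=O)C(F)(F)F)C(F)(F)F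
Why: Kinetic enolisation at the unhindered C2 methylene (C4–H is tertiary and flanked by quaternary C5) and O-sulfonylation of the enolate at −78 °C, with base kept in excess during the addition so that no proton exchange leads to the C4 enolate, which would expel the aryloxide; C4 and C5 are not touched.

Step 10
Reactants: 20 (3S,5R,6S)-5-[2-(1,3-dioxolan-2-yl)ethyl]-5-methyl-6-{[(2-oxo-2H-chromen-7-yl)oxy]methyl}-3-(prop-1-en-2-yl)cyclohex-1-en-1-yl trifluoromethanesulfonate
Product: 21 7-{[(1R,4S,6R)-6-[2-(1,3-dioxolan-2-yl)ethyl]-2,6-dimethyl-4-(prop-1-en-2-yl)cyclohex-2-en-1-yl]methoxy}-2H-chromen-2-one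
Conditions: CH3ZnCl (3 equiv), Pd(PPh3)4 (5 mol %), THF, 50 °C
Reagents that add atoms: methylzinc chloride, C[Zn]Cl
Why: Negishi coupling, in which zerovalent palladium inserts into the enol triflate, CH3ZnCl transmetalates and reductive elimination forms C3–CH3 with the double bond fixed at C2=C3; the organozinc leaves the lactone, the aryl ether and the acetal alone.

Step 11
Reactants: 21 7-{[(1R,4S,6R)-6-[2-(1,3-dioxolan-2-yl)ethyl]-2,6-dimethyl-4-(prop-1-en-2-yl)cyclohex-2-en-1-yl]methoxy}-2H-chromen-2-one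
Product: 22 3-[(1R,2R,5S)-1,3-dimethyl-2-{[(2-oxo-2H-chromen-7-yl)oxy]methyl}-5-(prop-1-en-2-yl)cyclohex-3-en-1-yl]propanal
Conditions: 1 M aq HCl, THF, rt
Reagents that add atoms: water, O
Why: Acid-catalysed acetal hydrolysis through the oxocarbenium ion; dilute acid at room temperature should spare the skipped diene, the aryl ether and the lactone.

Step 12
Reactants: 22 3-[(1R,2R,5S)-1,3-dimethyl-2-{[(2-oxo-2H-chromen-7-yl)oxy]methyl}-5-(prop-1-en-2-yl)cyclohex-3-en-1-yl]propanal
Product: 23 3-[(1R,2R,5S)-1,3-dimethyl-2-{[(2-oxo-2H-chromen-7-yl)oxy]methyl}-5-(prop-1-en-2-yl)cyclohex-3-en-1-yl]propanoic acid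
Conditions: NaClO2, NaH2PO4, 2-methylbut-2-ene (20 equiv), t-BuOH/H2O, 0 °C to rt
Reagents that add atoms: sodium chlorite, [Na+].[O-]Cl=O
Why: Pinnick oxidation, in which chlorous acid adds to the aldehyde and fragments to the acid and HOCl, which the excess 2-methylbut-2-ene scavenges so that the two alkenes and the electron-rich arene are spared; no stereocentre is involved.

**Compound list**

1 | cyclohex-2-en-1-one | O=C1C=CCCC1 | starting material
2 | isopropenylboronic acid pinacol ester (4,4,5,5-tetramethyl-2-(prop-1-en-2-yl)-1,3,2-dioxaborolane) | C=C(C)B1OC(C)(C)C(C)(C)O1 | starting material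
3 | (R)-3-(prop-1-en-2-yl)cyclohexan-1-one | C=C(C)[C@@H]1CCCC(=O)C1 | intermediate
4 | lithium (5R)-5-(prop-1-en-2-yl)cyclohex-1-en-1-olate (formed in the flask) | C=C(C)[C@@H]1CCC=C([O-])C1.[Li+] | intermediate
5 | trimethyl{[(5R)-5-(prop-1-en-2-yl)cyclohex-1-en-1-yl]oxy}silane | C=C(C)[C@@H]1CCC=C(O[Si](C)(C)C)C1 | intermediate
6 | (R)-5-(prop-1-en-2-yl)cyclohex-2-en-1-one | C=C(C)[C@@H]1CC=CC(=O)C1 | intermediate
7 | 2-(2-bromoethyl)-1,3-dioxolane | BrCCC1OCCO1 | starting material
8 | [2-(1,3-dioxolan-2-yl)ethyl]magnesium bromide (formed in the flask) | Br[Mg]CCC1OCCO1 | intermediate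
9 | (5R)-1-[2-(1,3-dioxolan-2-yl)ethyl]-5-(prop-1-en-2-yl)cyclohex-2-en-1-ol, both carbinol epimers | C=C(C)[C@@H]1CC=CC(O)(CCC2OCCO2)C1 | intermediate
10 | (5S)-3-[2-(1,3-dioxolan-2-yl)ethyl]-5-(prop-1-en-2-yl)cyclohex-2-en-1-one | C=C(C)[C@@H]1CC(=O)C=C(CCC2OCCO2)C1 | intermediate
11 | umbelliferone (7-hydroxy-2H-chromen-2-one) | O=c1ccc2ccc(O)cc2o1 | starting material
12 | 7-[(methylsulfanyl)methoxy]-2H-chromen-2-one | CSCOc1ccc2ccc(=O)oc2c1 | intermediate
13 | 7-(chloromethoxy)-2H-chromen-2-one | ClCOc1ccc2ccc(=O)oc2c1 | intermediate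
14 | methyllithium | [Li]C | starting material
15 | copper iodide CuI | [Cu]I | starting material
16 | lithium dimethylcuprate (formed in the flask) | [Li+].C[Cu-]C | intermediate
17 | lithium (3R,5S)-3-[2-(1,3-dioxolan-2-yl)ethyl]-3-methyl-5-(prop-1-en-2-yl)cyclohex-1-en-1-olate (formed in the flask) | C=C(C)[C@@H]1CC([O-])=C[C@](C)(CCC2OCCO2)C1.[Li+] | intermediate
18 | (2S,3R,5S)-3-[2-(1,3-dioxolan-2-yl)ethyl]-3-methyl-2-{[(2-oxo-2H-chromen-7-yl)oxy]methyl}-5-(prop-1-en-2-yl)cyclohexan-1-one | C=C(C)[C@@H]1CC(=O)[C@H](COc2ccc3ccc(=O)oc3c2)[C@](C)(CCC2OCCO2)C1 | intermediate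
19 | potassium (3S,5R,6S)-5-[2-(1,3-dioxolan-2-yl)ethyl]-5-methyl-6-{[(2-oxo-2H-chromen-7-yl)oxy]methyl}-3-(prop-1-en-2-yl)cyclohex-1-en-1-olate (formed in the flask) | C=C(C)[C@@H]1C=C([O-])[C@H](COc2ccc3ccc(=O)oc3c2)[C@](C)(CCC2OCCO2)C1.[K+] | intermediate
20 | (3S,5R,6S)-5-[2-(1,3-dioxolan-2-yl)ethyl]-5-methyl-6-{[(2-oxo-2H-chromen-7-yl)oxy]methyl}-3-(prop-1-en-2-yl)cyclohex-1-en-1-yl trifluoromethanesulfonate | C=C(C)[C@@H]1C=C(OS(=O)(=O)C(F)(F)F)[C@H](COc2ccc3ccc(=O)oc3c2)[C@](C)(CCC2OCCO2)C1 | intermediate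
21 | 7-{[(1R,4S,6R)-6-[2-(1,3-dioxolan-2-yl)ethyl]-2,6-dimethyl-4-(prop-1-en-2-yl)cyclohex-2-en-1-yl]methoxy}-2H-chromen-2-one | C=C(C)[C@@H]1C=C(C)[C@H](COc2ccc3ccc(=O)oc3c2)[C@](C)(CCC2OCCO2)C1 | intermediate
22 | 3-[(1R,2R,5S)-1,3-dimethyl-2-{[(2-oxo-2H-chromen-7-yl)oxy]methyl}-5-(prop-1-en-2-yl)cyclohex-3-en-1-yl]propanal | C=C(C)[C@@H]1C=C(C)[C@H](COc2ccc3ccc(=O)oc3c2)[C@](C)(CCC=O)C1 | intermediate
23 | 3-[(1R,2R,5S)-1,3-dimethyl-2-{[(2-oxo-2H-chromen-7-yl)oxy]methyl}-5-(prop-1-en-2-yl)cyclohex-3-en-1-yl]propanoic acid | C=C(C)[C@@H]1C=C(C)[C@H](COc2ccc3ccc(=O)oc3c2)[C@](C)(CCC(=O)O)C1 | target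

**Step count**

Total: 12 steps. Longest linear sequence: 10 steps (steps 1–5 and 8–12); the chloride 13 is a two-step branch (steps 6–7).

**Steps most likely to fail**

Step 8. The congested enolate next to the new quaternary carbon may be alkylated on oxygen, the chloride may be consumed by methylcopper species before the enolate reacts, or the product may lose the aryloxide by elimination while enolate is still present. The fallback replaces the chloromethyl ether by formaldehyde and forms the aryl ether afterwards. It sets out from 10. Me2CuLi in the presence of Me3SiCl (Et2O/THF, −78 to 0 °C) should give, with the same facial sense, the silyl enol ether trimethyl{[(3R,5S)-3-[2-(1,3-dioxolan-2-yl)ethyl]-3-methyl-5-(prop-1-en-2-yl)cyclohex-1-en-1-yl]oxy}silane F1, isolated free of copper. CH3Li (THF, 0 °C) regenerates the lithium enolate, and monomeric formaldehyde at −78 °C should add anti to the axial C5 methyl to give the hydroxymethyl ketone (2S,3R,5S)-3-[2-(1,3-dioxolan-2-yl)ethyl]-2-(hydroxymethyl)-3-methyl-5-(prop-1-en-2-yl)cyclohexan-1-one F2. Mitsunobu etherification of F2 with umbelliferone 11 (PPh3, diisopropyl azodicarboxylate, THF, 0 °C) forms the C7–O bond and comes back to the route at 18.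

Step 9. Proton exchange may carry the C2 enolate over to the C4 side, which expels coumarin-7-olate, and the amide base or the enolate may attack the coumarin. The fallback postpones the coumarin until after the enol triflate chemistry. It sets out from 10 and runs through F1 and F2 as described above. Silylation (t-BuMe2SiCl, imidazole, DMF) gives the silyl ether (2S,3R,5S)-2-{[(tert-butyldimethylsilyl)oxy]methyl}-3-[2-(1,3-dioxolan-2-yl)ethyl]-3-methyl-5-(prop-1-en-2-yl)cyclohexan-1-one F3, whose silyloxide is a far poorer leaving group and which carries no lactone. The same kinetic triflation (KN(SiMe3)2, Comins reagent, THF, −78 °C) should give the enol triflate (3S,5R,6S)-6-{[(tert-butyldimethylsilyl)oxy]methyl}-5-[2-(1,3-dioxolan-2-yl)ethyl]-5-methyl-3-(prop-1-en-2-yl)cyclohex-1-en-1-yl trifluoromethanesulfonate F4, and Negishi methylation (CH3ZnCl, Pd(PPh3)4, THF) the diene tert-butyl{[(1R,4S,6R)-6-[2-(1,3-dioxolan-2-yl)ethyl]-2,6-dimethyl-4-(prop-1-en-2-yl)cyclohex-2-en-1-yl]methoxy}dimethylsilane F5. n-Bu4NF (THF) frees the primary alcohol [(1R,4S,6R)-6-[2-(1,3-dioxolan-2-yl)ethyl]-2,6-dimethyl-4-(prop-1-en-2-yl)cyclohex-2-en-1-yl]methanol F6, and Mitsunobu coupling of F6 with umbelliferone 11 rejoins the route at 21.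

Step 2. Proton removal at C6 (the α-carbon next to C1) may compete with removal at C4; after step 3 that portion becomes the achiral conjugated dienone and material is lost. The fallback fixes the position of the double bond before the stereocentre is made. It sets out from 1. LiN(i-Pr)2 (THF, −78 °C) deprotonates the enone only at its saturated α-carbon, and PhSSPh gives 6-(phenylsulfanyl)cyclohex-2-en-1-one F7. The rhodium/(R)-BINAP addition of 2 (Rh(acac)(C2H4)2, dioxane/H2O, no added base) should then give (5R)-2-(phenylsulfanyl)-5-(prop-1-en-2-yl)cyclohexan-1-one F8, with the sulfur on the carbon that must become olefinic and the new centre under catalyst control. NaIO4 (MeOH/H2O) gives the sulfoxide (5R)-2-(benzenesulfinyl)-5-(prop-1-en-2-yl)cyclohexan-1-one F9, and thermal syn-elimination (toluene, CaCO3, 110 °C), which can only go toward the one adjacent CH2, comes back to the route at 6.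

**Further compounds**

F1 | step 8 | trimethyl{[(3R,5S)-3-[2-(1,3-dioxolan-2-yl)ethyl]-3-methyl-5-(prop-1-en-2-yl)cyclohex-1-en-1-yl]oxy}silane | C=C(C)[C@@H]1CC(O[Si](C)(C)C)=C[C@](C)(CCC2OCCO2)C1
F2 | step 8 | (2S,3R,5S)-3-[2-(1,3-dioxolan-2-yl)ethyl]-2-(hydroxymethyl)-3-methyl-5-(prop-1-en-2-yl)cyclohexan-1-one | C=C(C)[C@@H]1CC(=O)[C@H](CO)[C@](C)(CCC2OCCO2)C1
F3 | step 9 | (2S,3R,5S)-2-{[(tert-butyldimethylsilyl)oxy]methyl}-3-[2-(1,3-dioxolan-2-yl)ethyl]-3-methyl-5-(prop-1-en-2-yl)cyclohexan-1-one | C=C(C)[C@@H]1CC(=O)[C@H](CO[Si](C)(C)C(C)(C)C)[C@](C)(CCC2OCCO2)C1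
F4 | step 9 | (3S,5R,6S)-6-{[(tert-butyldimethylsilyl)oxy]methyl}-5-[2-(1,3-dioxolan-2-yl)ethyl]-5-methyl-3-(prop-1-en-2-yl)cyclohex-1-en-1-yl trifluoromethanesulfonate | C=C(C)[C@@H]1C=C(OS(=O)(=O)C(F)(F)F)[C@H](CO[Si](C)(C)C(C)(C)C)[C@](C)(CCC2OCCO2)C1
F5 | step 9 | tert-butyl{[(1R,4S,6R)-6-[2-(1,3-dioxolan-2-yl)ethyl]-2,6-dimethyl-4-(prop-1-en-2-yl)cyclohex-2-en-1-yl]methoxy}dimethylsilane | C=C(C)[C@@H]1C=C(C)[C@H](CO[Si](C)(C)C(C)(C)C)[C@](C)(CCC2OCCO2)C1
F6 | step 9 | [(1R,4S,6R)-6-[2-(1,3-dioxolan-2-yl)ethyl]-2,6-dimethyl-4-(prop-1-en-2-yl)cyclohex-2-en-1-yl]methanol | C=C(C)[C@@H]1C=C(C)[C@H](CO)[C@](C)(CCC2OCCO2)C1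
F7 | step 2 | 6-(phenylsulfanyl)cyclohex-2-en-1-one (racemic) | O=C1C=CCCC1Sc1ccccc1
F8 | step 2 | (5R)-2-(phenylsulfanyl)-5-(prop-1-en-2-yl)cyclohexan-1-one (both C2 epimers) | C=C(C)[C@@H]1CCC(Sc2ccccc2)C(=O)C1
F9 | step 2 | (5R)-2-(benzenesulfinyl)-5-(prop-1-en-2-yl)cyclohexan-1-one (isomers at C2 and sulfur) | C=C(C)[C@@H]1CCC(S(=O)c2ccccc2)C(=O)C1
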